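The 7‑oxabicyclo[2.2.1]heptane is cut at C1–O7, C1–C6 and C4–C5: its C1–O7–C4 ether bridge is read as a cyclic carbonyl ylide and the C5–C6 ethano bridge as ethylene. One rhodium‑catalysed operation on an acyclic diazo keto aldehyde (diazo carbon C1 bearing the methyl, ketone C2, quaternary CMe2 at C3, aldehyde C4) should therefore close both oxolane rings and the six‑membered carbocycle and set both bridgehead stereocentres. The C2 ketone is left as the handle for an exo‑selective radical C–C bond to the side chain. The E‑alkene and the arene are then attached by stereospecific carboalumination and Negishi coupling.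

Key step: step 7

Assumption: the enantiomer of Rh2(PTTL)4 that gives the (1S,4R) cycloadduct is used in step 7; the sense of induction is not assigned in advance.
Numbering: C1–C6 and O7 are the positions of the oxabicyclic core (C1 methyl‑bearing bridgehead, C2 side‑chain carbon, C3 CMe2, C4 CH bridgehead, C5–C6 ethano bridge, O7).

Step 1
Reactants: 1 methyl 3-hydroxy-2,2-dimethylpropanoate
Product: 2 methyl 3-[(tert-butyldimethylsilyl)oxy]-2,2-dimethylpropanoate
Conditions: TBSCl, imidazole, DMF, rt
Reagents that add atoms: tert-butyldimethylsilyl chloride, CC(C)(C)[Si](C)(C)Cl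
Why: Imidazole‑promoted silylation of an unhindered primary alcohol should be clean and masks the future aldehyde carbon C4 through the basic and organometallic steps.

Step 2
Reactants: 2 methyl 3-[(tert-butyldimethylsilyl)oxy]-2,2-dimethylpropanoate
Product: 3 3-[(tert-butyldimethylsilyl)oxy]-N-methoxy-N,2,2-trimethylpropanamide
Conditions: MeNH(OMe)·HCl, iPrMgCl (3 equiv), THF, −20 to 0 °C
Reagents that add atoms: N,O-dimethylhydroxylamine hydrochloride, CNOC.Cl
Why: Weinreb amide formation by ester aminolysis: the small chloromagnesium N-methoxy-N-methylamide made in situ should acylate even at the neopentyl‑type ester, and the silyl ether is inert to it.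

Step 3
Reactants: 3 3-[(tert-butyldimethylsilyl)oxy]-N-methoxy-N,2,2-trimethylpropanamide
Product: 4 1-[(tert-butyldimethylsilyl)oxy]-2,2-dimethylpentan-3-one
Conditions: EtMgBr, THF, 0 °C; aq. NH4Cl
Reagents that add atoms: ethylmagnesium bromide, CC[Mg]Br
Why: Weinreb ketone synthesis: the chelated magnesium adduct persists until the quench, so a single ethyl group (future C1 and its methyl) should be delivered without over‑addition.

Step 4
Reactants: 4 1-[(tert-butyldimethylsilyl)oxy]-2,2-dimethylpentan-3-one
Product: 6 1-[(tert-butyldimethylsilyl)oxy]-4-diazo-2,2-dimethylpentan-3-one, via trifluoroacetyl diketone 5 (not isolated)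
Conditions: LiN(SiMe3)2, THF, −78 °C; CF3CO2CH2CF3; aq. NH4Cl; then 4-acetamidobenzenesulfonyl azide, Et3N, H2O (1 equiv), MeCN, rt
Reagents that add atoms: 4-acetamidobenzenesulfonyl azide, CC(=O)Nc1ccc(cc1)S(=O)(=O)N=[N+]=[N-]
Why: Detrifluoroacetylative (Regitz‑type deacylative) diazo transfer: the ethyl CH2 is the only enolisable position, C‑trifluoroacetylation activates it, and the sulfonyl azide should then deliver N2 while the trifluoroacetyl group passes to the sulfonamide nitrogen.

Step 5
Reactants: 6 1-[(tert-butyldimethylsilyl)oxy]-4-diazo-2,2-dimethylpentan-3-one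
Product: 7 4-diazo-1-hydroxy-2,2-dimethylpentan-3-one
Conditions: Bu4NF, AcOH, THF, 0 °C to rt
Reagents that add atoms: none
Why: Fluoride‑driven Si–O cleavage; the acetic acid buffer should prevent retro‑aldol loss of formaldehyde from the alkoxide and is too weak an acid to protonate the diazo ketone.

Step 6
Reactants: 7 4-diazo-1-hydroxy-2,2-dimethylpentan-3-one
Product: 8 4-diazo-2,2-dimethyl-3-oxopentanal
Conditions: Dess–Martin periodinane, pyridine, CH2Cl2, 0 °C
Reagents that add atoms: none
Why: Dess–Martin oxidation under pyridine buffer is neutral and fast, should leave the diazo ketone intact, and gives an aldehyde whose quaternary α‑carbon rules out enolisation and self‑condensation.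

Step 7
Reactants: 8 4-diazo-2,2-dimethyl-3-oxopentanal and 9 ethylene
Product: 11 (1S,4R)-1,3,3-trimethyl-7-oxabicyclo[2.2.1]heptan-2-one, via cyclic carbonyl ylide 10 (not isolated)
Conditions: Rh2(PTTL)4 [dirhodium tetrakis(N-phthaloyl-tert-leucinate)] (1 mol%; of the handedness that delivers (1S,4R)-11), ethylene (20 bar), PhCF3, 0 °C, 8 added over 4 h
Reagents that add atoms: none
Why: Rh2(PTTL)4 expels N2 from 8 to give a divalent‑rhodium carbenoid at C1, and the aldehyde oxygen O7, held close by the C3 gem‑dimethyl group, attacks the carbenoid carbon in a 5‑exo‑type closure that forms the first oxolane (O7-C1-C2-C3-C4) as the catalyst‑associated carbonyl ylide 10. Ethylene then adds suprafacially to the ylide termini C1 and C4 in a concerted [3+2] dipolar cycloaddition that forms C1–C6 and C4–C5 together and so closes the second oxolane (O7-C1-C6-C5-C4) and the six‑membered carbocycle at once. The closest known reaction type is the dirhodium‑carboxylate cyclisation–cycloaddition cascade of 1-diazo-2,4-diones through five‑membered carbonyl ylides, including its enantioselective form with chiral dirhodium carboxylates. C1 and C4 are created together and the bridge ties their relative configuration, so only the absolute sense is open; it should be set by the chiral N‑phthaloyl‑tert‑leucinate ligands, which shield one face of the planar ylide while it is still bound to rhodium. Enantiofacial selection is the only selectivity required, because ethylene is symmetric and poses no regiochemical or endo/exo question. Chemoselectivity rests on the substrate and the conditions: the quaternary C3 makes ring closure fast and denies the ylide an α‑hydrogen for proton transfer, the bulky carboxylates at 0 °C disfavour 1,2‑hydride shift from the C1 methyl group, and slow addition of 8 into excess ethylene keeps the free aldehyde, the only other dipolarophile, at a low level.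

Step 8
Reactants: 11 (1S,4R)-1,3,3-trimethyl-7-oxabicyclo[2.2.1]heptan-2-one
Product: 12 (1S,2S,4R)-1,3,3-trimethyl-7-oxabicyclo[2.2.1]heptan-2-ol
Conditions: LiAlH4, Et2O, 0 °C
Reagents that add atoms: none
Why: Hydride reduction of the hindered ketone: LiAlH4 should attack the exo face (syn to O7) to give mainly the 2‑endo alcohol, and the C2 configuration is without consequence because C2 becomes a planar radical in step 10.

Step 9
Reactants: 12 (1S,2S,4R)-1,3,3-trimethyl-7-oxabicyclo[2.2.1]heptan-2-ol
Product: 14 O-[(1S,2S,4R)-1,3,3-trimethyl-7-oxabicyclo[2.2.1]heptan-2-yl] S-methyl carbonodithioate, via sodium xanthate salt 13 (not isolated)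
Conditions: NaH, imidazole (cat.), THF, 0 °C to reflux; CS2; MeI, rt
Reagents that add atoms: carbon disulfide, S=C=S; iodomethane, CI
Why: Xanthate formation (first stage of a Barton–McCombie‑type radical generation): the alkoxide should add to the small electrophile CS2 despite the two flanking quaternary carbons, and S‑methylation fixes the dithiocarbonate.

Step 10
Reactants: 14 O-[(1S,2S,4R)-1,3,3-trimethyl-7-oxabicyclo[2.2.1]heptan-2-yl] S-methyl carbonodithioate and 15 methyl acrylate
Product: 17 methyl 3-[(1S,2R,4R)-1,3,3-trimethyl-7-oxabicyclo[2.2.1]heptan-2-yl]propanoate, via C2 radical 16 (not isolated)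
Conditions: Bu3SnH (syringe pump), AIBN (cat.), 15 (10 equiv), PhMe, 100 °C
Reagents that add atoms: none
Why: Giese reaction: the stannyl radical adds to the thiocarbonyl sulfur, β‑scission releases the nucleophilic secondary C2 radical, and this should add to the acrylate terminus on the exo face (syn to O7), the endo face being screened by the C5–C6 bridge, which sets C2 as R before hydrogen transfer from Bu3SnH carries the chain.

Step 11
Reactants: 17 methyl 3-[(1S,2R,4R)-1,3,3-trimethyl-7-oxabicyclo[2.2.1]heptan-2-yl]propanoate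
Product: 19 (1S,2R,4R)-2-(but-3-yn-1-yl)-1,3,3-trimethyl-7-oxabicyclo[2.2.1]heptane, via aldehyde 18 (not isolated)
Conditions: iBu2AlH (1.1 equiv), CH2Cl2, −78 °C; then MeOH, K2CO3, dimethyl (1-diazo-2-oxopropyl)phosphonate, −78 °C to rt
Reagents that add atoms: dimethyl (1-diazo-2-oxopropyl)phosphonate, COP(=O)(OC)C(=[N+]=[N-])C(C)=O
Why: Partial ester reduction by iBu2AlH at low temperature gives an aluminium hemiacetal that releases the aldehyde on methanolysis, and Seyferth–Gilbert homologation with the Ohira–Bestmann reagent in the same flask should convert it into the terminal alkyne; C2 is remote from the carbonyl and cannot epimerise.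

Step 12
Reactants: 19 (1S,2R,4R)-2-(but-3-yn-1-yl)-1,3,3-trimethyl-7-oxabicyclo[2.2.1]heptane
Product: 21 (1S,2R,4R)-2-[(3E)-4-iodo-3-methylbut-3-en-1-yl]-1,3,3-trimethyl-7-oxabicyclo[2.2.1]heptane, via alkenylalane 20 (not isolated)
Conditions: AlMe3 (3 equiv), Cp2ZrCl2 (0.3 equiv), CH2Cl2, 0 °C to rt; then I2, THF, −30 to 0 °C
Reagents that add atoms: trimethylaluminium, C[Al](C)C; iodine, II
Why: Zirconium‑catalysed Negishi carboalumination adds methyl and aluminium syn across the alkyne with methyl at the internal carbon, and iodinolysis of the C–Al bond with retention should give the E alkenyl iodide, which fixes the alkene geometry of the target.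

Step 13
Reactants: 22 methyl 4-hydroxy-3-methylbenzoate
Product: 23 methyl 4-[(2,2-dimethylpropanoyl)oxy]-3-methylbenzoate
Conditions: pivaloyl chloride, Et3N, DMAP (cat.), CH2Cl2, 0 °C to rt
Reagents that add atoms: pivaloyl chloride, CC(C)(C)C(Cl)=O
Why: DMAP‑catalysed O‑acylation of the phenol gives a pivalate that deactivates the ring for the next step, is too hindered for acyl transfer to a benzylic organometallic, and is cleaved in the final saponification.

Step 14
Reactants: 23 methyl 4-[(2,2-dimethylpropanoyl)oxy]-3-methylbenzoate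
Product: 24 methyl 3-(bromomethyl)-4-[(2,2-dimethylpropanoyl)oxy]benzoate
Conditions: NBS, AIBN (cat.), PhCF3, 85 °C
Reagents that add atoms: N-bromosuccinimide, O=C1CCC(=O)N1Br
Why: Wohl–Ziegler benzylic bromination: the ring methyl carries the only benzylic C–H bonds, and both ester groups deactivate the ring against electrophilic bromination.

Step 15
Reactants: 21 (1S,2R,4R)-2-[(3E)-4-iodo-3-methylbut-3-en-1-yl]-1,3,3-trimethyl-7-oxabicyclo[2.2.1]heptane and 24 methyl 3-(bromomethyl)-4-[(2,2-dimethylpropanoyl)oxy]benzoate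
Product: 26 methyl 4-[(2,2-dimethylpropanoyl)oxy]-3-{(2E)-3-methyl-5-[(1S,2R,4R)-1,3,3-trimethyl-7-oxabicyclo[2.2.1]heptan-2-yl]pent-2-en-1-yl}benzoate, via benzylzinc bromide 25 (not isolated)
Conditions: 24, Zn dust, LiCl, THF, 0 °C to rt; then 21, Pd(PPh3)4 (3 mol%), THF, 40 °C
Reagents that add atoms: none
Why: Negishi cross‑coupling: LiCl‑assisted zinc insertion should give a benzylic zinc bromide that tolerates both esters, and zerovalent‑palladium‑catalysed coupling with the alkenyl iodide forms the ArCH2–CH= bond with retention of the E geometry and no possibility of allylic transposition.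

Step 16
Reactants: 26 methyl 4-[(2,2-dimethylpropanoyl)oxy]-3-{(2E)-3-methyl-5-[(1S,2R,4R)-1,3,3-trimethyl-7-oxabicyclo[2.2.1]heptan-2-yl]pent-2-en-1-yl}benzoate
Product: 27 4-hydroxy-3-{(2E)-3-methyl-5-[(1S,2R,4R)-1,3,3-trimethyl-7-oxabicyclo[2.2.1]heptan-2-yl]pent-2-en-1-yl}benzoic acid
Conditions: LiOH, THF/MeOH/H2O, 55 °C; then 1 M HCl to pH 4, 0 °C
Reagents that add atoms: lithium hydroxide, [Li+].[OH-]
Why: Saponification (acyl–oxygen cleavage of the methyl ester and the aryl pivalate by hydroxide) followed by mild acidification should free the acid and the phenol without acid‑promoted chroman formation or opening of the bridged ether.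

Compound list
1 | methyl 3-hydroxy-2,2-dimethylpropanoate | COC(=O)C(C)(C)CO | starting material
2 | methyl 3-[(tert-butyldimethylsilyl)oxy]-2,2-dimethylpropanoate | COC(=O)C(C)(C)CO[Si](C)(C)C(C)(C)C | intermediate
3 | 3-[(tert-butyldimethylsilyl)oxy]-N-methoxy-N,2,2-trimethylpropanamide | CON(C)C(=O)C(C)(C)CO[Si](C)(C)C(C)(C)C | intermediate
4 | 1-[(tert-butyldimethylsilyl)oxy]-2,2-dimethylpentan-3-one | CCC(=O)C(C)(C)CO[Si](C)(C)C(C)(C)C | intermediate
5 | 6-[(tert-butyldimethylsilyl)oxy]-1,1,1-trifluoro-3,5,5-trimethylhexane-2,4-dione (not isolated) | CC(C(=O)C(F)(F)F)C(=O)C(C)(C)CO[Si](C)(C)C(C)(C)C | intermediate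
6 | 1-[(tert-butyldimethylsilyl)oxy]-4-diazo-2,2-dimethylpentan-3-one | CC(=[N+]=[N-])C(=O)C(C)(C)CO[Si](C)(C)C(C)(C)C | intermediate
7 | 4-diazo-1-hydroxy-2,2-dimethylpentan-3-one | CC(=[N+]=[N-])C(=O)C(C)(C)CO | intermediate
8 | 4-diazo-2,2-dimethyl-3-oxopentanal | CC(=[N+]=[N-])C(=O)C(C)(C)C=O | intermediate
9 | ethylene | C=C | starting material
10 | 3,3,5-trimethyl-3H-furan-1-ium-4-olate, the cyclic carbonyl ylide (not isolated) | CC1=C([O-])C(C)(C)C=[O+]1 | intermediate
11 | (1S,4R)-1,3,3-trimethyl-7-oxabicyclo[2.2.1]heptan-2-one | O=C1C(C)(C)[C@H]2CC[C@]1(C)O2 | intermediate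
12 | (1S,2S,4R)-1,3,3-trimethyl-7-oxabicyclo[2.2.1]heptan-2-ol (2-endo) | O[C@H]1C(C)(C)[C@H]2CC[C@]1(C)O2 | intermediate
13 | sodium O-[(1S,2S,4R)-1,3,3-trimethyl-7-oxabicyclo[2.2.1]heptan-2-yl] carbonodithioate (not isolated) | [Na+].[S-]C(=S)O[C@H]1C(C)(C)[C@H]2CC[C@]1(C)O2 | intermediate
14 | O-[(1S,2S,4R)-1,3,3-trimethyl-7-oxabicyclo[2.2.1]heptan-2-yl] S-methyl carbonodithioate | CSC(=S)O[C@H]1C(C)(C)[C@H]2CC[C@]1(C)O2 | intermediate
15 | methyl acrylate | C=CC(=O)OC | starting material
16 | (1R,4R)-1,3,3-trimethyl-7-oxabicyclo[2.2.1]heptan-2-yl radical (not isolated) | [CH]1C(C)(C)[C@H]2CC[C@]1(C)O2 | intermediate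
17 | methyl 3-[(1S,2R,4R)-1,3,3-trimethyl-7-oxabicyclo[2.2.1]heptan-2-yl]propanoate | COC(=O)CC[C@@H]1C(C)(C)[C@H]2CC[C@]1(C)O2 | intermediate
18 | 3-[(1S,2R,4R)-1,3,3-trimethyl-7-oxabicyclo[2.2.1]heptan-2-yl]propanal (not isolated) | O=CCC[C@@H]1C(C)(C)[C@H]2CC[C@]1(C)O2 | intermediate
19 | (1S,2R,4R)-2-(but-3-yn-1-yl)-1,3,3-trimethyl-7-oxabicyclo[2.2.1]heptane | C#CCC[C@@H]1C(C)(C)[C@H]2CC[C@]1(C)O2 | intermediate
20 | dimethyl{(1E)-2-methyl-4-[(1S,2R,4R)-1,3,3-trimethyl-7-oxabicyclo[2.2.1]heptan-2-yl]but-1-en-1-yl}alumane (not isolated) | C[Al](C)/C=C(\C)CC[C@@H]1C(C)(C)[C@H]2CC[C@]1(C)O2 | intermediate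
21 | (1S,2R,4R)-2-[(3E)-4-iodo-3-methylbut-3-en-1-yl]-1,3,3-trimethyl-7-oxabicyclo[2.2.1]heptane | I/C=C(\C)CC[C@@H]1C(C)(C)[C@H]2CC[C@]1(C)O2 | intermediate
22 | methyl 4-hydroxy-3-methylbenzoate | COC(=O)c1ccc(O)c(C)c1 | starting material
23 | methyl 4-[(2,2-dimethylpropanoyl)oxy]-3-methylbenzoate | COC(=O)c1ccc(OC(=O)C(C)(C)C)c(C)c1 | intermediate
24 | methyl 3-(bromomethyl)-4-[(2,2-dimethylpropanoyl)oxy]benzoate | COC(=O)c1ccc(OC(=O)C(C)(C)C)c(CBr)c1 | intermediate
25 | {5-(methoxycarbonyl)-2-[(2,2-dimethylpropanoyl)oxy]benzyl}zinc bromide (not isolated) | COC(=O)c1ccc(OC(=O)C(C)(C)C)c(C[Zn]Br)c1 | intermediate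
26 | methyl 4-[(2,2-dimethylpropanoyl)oxy]-3-{(2E)-3-methyl-5-[(1S,2R,4R)-1,3,3-trimethyl-7-oxabicyclo[2.2.1]heptan-2-yl]pent-2-en-1-yl}benzoate | COC(=O)c1ccc(OC(=O)C(C)(C)C)c(C/C=C(\C)CC[C@@H]2C(C)(C)[C@H]3CC[C@]2(C)O3)c1 | intermediate
27 | 4-hydroxy-3-{(2E)-3-methyl-5-[(1S,2R,4R)-1,3,3-trimethyl-7-oxabicyclo[2.2.1]heptan-2-yl]pent-2-en-1-yl}benzoic acid | C/C(=C\Cc1cc(C(=O)O)ccc1O)CC[C@@H]1C(C)(C)[C@H]2CC[C@]1(C)O2 | target

Total step count: 16 (steps 1–12 on the main line, steps 13–14 for the arene, steps 15–16 after convergence).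
Longest linear sequence: 14 steps (1–12, 15, 16).

Steps most likely to fail

Step 7. Ethylene is a less reactive dipolarophile than the alkenes normally used, so the ylide may leave the rhodium before it is captured and facial control by the ligand would then be lost; slow capture would also let the ylide decay. The fallback sets out from 8 and comes back at 12. The cycloaddition is run with achiral Rh2(OAc)4 under ethylene pressure to give racemic 1,3,3-trimethyl-7-oxabicyclo[2.2.1]heptan-2-one F1. LiAlH4 reduces it to the racemic 2‑endo alcohol (1RS,2RS,4SR)-1,3,3-trimethyl-7-oxabicyclo[2.2.1]heptan-2-ol F2. Its sodium alkoxide is carbamoylated with (S)-1-phenylethyl isocyanate and the two diastereomeric carbamates are separated by chromatography or crystallisation. (1S,2S,4R)-1,3,3-trimethyl-7-oxabicyclo[2.2.1]heptan-2-yl N-[(1S)-1-phenylethyl]carbamate F3 is then cleaved with LiAlH4 to give 12.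

Step 10. Hydrogen‑atom transfer from Bu3SnH to the doubly neopentyl C2 radical may outrun its addition to the acrylate (plain deoxygenation), or the adduct radical may add further acrylate. The fallback sets out from 14 and comes back at 18. Keck radical allylation of 14 with allyltributylstannane and AIBN (PhH, 80 °C), a chain that contains no hydride donor, should give by the same exo attack (1S,2R,4R)-1,3,3-trimethyl-2-(prop-2-en-1-yl)-7-oxabicyclo[2.2.1]heptane F4. Hydroboration with 9-borabicyclo[3.3.1]nonane and NaOH/H2O2 work‑up gives 3-[(1S,2R,4R)-1,3,3-trimethyl-7-oxabicyclo[2.2.1]heptan-2-yl]propan-1-ol F5. Dess–Martin oxidation then gives aldehyde 18, which is taken through the Ohira–Bestmann half of step 11.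

Step 4. C‑Trifluoroacetylation of the hindered lithium enolate may stay incomplete, or diazo transfer to the α‑methyl diketone may be slow and be overtaken by cleavage back to 4. The fallback sets out from 2 and comes back at 6. The ester is cleaved with Me3SiOK (THF, 50 °C; citric acid work‑up) to 3-[(tert-butyldimethylsilyl)oxy]-2,2-dimethylpropanoic acid F6. 1-Chloro-N,N,2-trimethylprop-1-en-1-amine converts it under neutral conditions into 3-[(tert-butyldimethylsilyl)oxy]-2,2-dimethylpropanoyl chloride F7. Acylation of excess diazoethane (Et2O, −20 °C, Arndt–Eistert‑type) then gives 6 directly.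

Further compounds
F1 | step 7 | racemic 1,3,3-trimethyl-7-oxabicyclo[2.2.1]heptan-2-one | O=C1C(C)(C)C2CCC1(C)O2
F2 | step 7 | racemic (1RS,2RS,4SR)-1,3,3-trimethyl-7-oxabicyclo[2.2.1]heptan-2-ol (2-endo) | OC1C(C)(C)C2CCC1(C)O2
F3 | step 7 | (1S,2S,4R)-1,3,3-trimethyl-7-oxabicyclo[2.2.1]heptan-2-yl N-[(1S)-1-phenylethyl]carbamate | C[C@H](NC(=O)O[C@H]1C(C)(C)[C@H]2CC[C@]1(C)O2)c1ccccc1
F4 | step 10 | (1S,2R,4R)-1,3,3-trimethyl-2-(prop-2-en-1-yl)-7-oxabicyclo[2.2.1]heptane | C=CC[C@@H]1C(C)(C)[C@H]2CC[C@]1(C)O2
F5 | step 10 | 3-[(1S,2R,4R)-1,3,3-trimethyl-7-oxabicyclo[2.2.1]heptan-2-yl]propan-1-ol | OCCC[C@@H]1C(C)(C)[C@H]2CC[C@]1(C)O2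
F6 | step 4 | 3-[(tert-butyldimethylsilyl)oxy]-2,2-dimethylpropanoic acid | OC(=O)C(C)(C)CO[Si](C)(C)C(C)(C)C
F7 | step 4 | 3-[(tert-butyldimethylsilyl)oxy]-2,2-dimethylpropanoyl chloride | ClC(=O)C(C)(C)CO[Si](C)(C)C(C)(C)C
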